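All runs are calculated from invented constants; the scatter is artificial.

G, the substrate, takes up E to give L, and L slips on into Z. The readings of the three earlier runs sum close to the charge, so these are the species to count. You want the L standing at the end of two flasks.

| flask | G | E | remark | time |
|---|---|---|---|---|
| east | 0.038 M | 0.137 M | run made earlier |  |
| south-east | 0.057 M | 0.137 M | run made earlier |  |
| west | 0.076 M | 0.069 M | run made earlier |  |
| zeta | 0.076 M | 0.137 M |  | 4.0 min |
| gamma | 0.076 M | 0.137 M |  | 5.0 min |

| run | time / min | G / % | L / % | Z / % |
|---|---|---|---|---|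
| east | 0.667 | 34.8 | 63.0 | 3.0 |
| east | 1.33 | 13.3 | 78.9 | 7.3 |
| east | 2.00 | 5.4 | 81.2 | 13.3 |
| east | 3.00 | 1.7 | 78.0 | 20.8 |
| east | 4.00 | 0 | 72.2 | 28.0 |
| east | 5.00 | 0 | 65.9 | 33.5 |
| south-east | 0.667 | 36.2 | 60.4 | 2.7 |
| south-east | 1.33 | 16.4 | 76.7 | 7.8 |
| south-east | 2.00 | 7.2 | 80.1 | 12.7 |
| south-east | 3.00 | 3.0 | 77.7 | 20.8 |
| south-east | 4.00 | 1.0 | 71.7 | 27.2 |
| south-east | 5.00 | 0.6 | 66.5 | 33.1 |
| west | 0.417 | 73.2 | 27.0 | 1.1 |
| west | 1.33 | 46.4 | 48.6 | 4.2 |
| west | 2.00 | 37.4 | 54.4 | 7.9 |
| west | 3.00 | 29.7 | 56.8 | 13.7 |
| west | 5.00 | 21.1 | 55.0 | 24.1 |

(readings scatter by 0.3 percentage points)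

- which of these there is most of at the end, counted by the G in it, zeta (Z / G / L)
- which of these there is most of at the end, counted by the G in it, gamma (Z / G / L)
- final amount of the leader among these, as a percentage of the G charged, in zeta
- final amount of the leader among these, as a percentage of the G charged, in gamma



Climb the ladder from the fastest rung. Taking the first step as first order in G and in E, with one E spent per G, the east reading at 1.33 min gives a rate constant of 13.2 /M/min. The west reading at 2.00 min, from a flask charged with less E than G, gives 13.3 /M/min. G is the limiting reagent in zeta and gamma. Integrating G over the run, a G there waits on average 0.805 min before it becomes L; in the east run the wait is 0.646 min.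

The next rung is the loss of L. Suppose the east L was all born at the start: its last reading then gives 0.0834 /min. But that L is younger than the clock, so go round again with its age, the time minus the wait. This gives 0.0958 /min, the leak constant, the part of the L present that passes net to Z each minute. Its half-life, 7.24 min, is longer than the wait.

So the top rung is simple. By the end, G is down to 1.80 % in zeta and 0.795 % in gamma, and the L is what reacted, decayed over its age. I reckon 72.3 % in zeta and 66.4 % in gamma, where L still holds more than the rest together.

The forecast names L and L as leaders, at 71.4 % in zeta and 65.8 % in gamma, a little below my figures, holding that “Z formation is first order in L and independent of concentration”.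

The flasks give L at 71.6 % in zeta and L at 66.7 % in gamma.

    G + E → L (k = 0.220 /M/s)
    L ⇌ Z (K = 2.00, k = 0.00180 /s)

Zeta's own L, put through the same age, returns a leak constant of 0.0990 /min. Gamma minus zeta in L is −4.9 percentage points, and the largest single effect in that gap is the loss of L to Z, both ways: take it away and the difference becomes 1 point. Now take the neighbour of gamma charged with 0.30 M of G, where E is the limiting reagent and 0 % of it is left at 5.00 min. There the wait belongs to E, 0.337 min, and the leak constant gives 29.2 % of L; that flask holds 29.6 %.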